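The numbers of this flask were chosen freely, and the outcome is calculated.

The process chemist reads the clock and I count reagent, and we disagree over what these charges of reagent do to the bis adduct at the end.

| setting | epsilon | theta | delta | alpha | gamma |
|---|---|---|---|---|---|
| substrate | 0.078 M | 0.078 M | 0.078 M | 0.078 M | 0.078 M |
| reagent | 0.0800 M | 0.100 M | 0.150 M | 0.250 M | 0.400 M |
| time | 6.0 min | 6.0 min | 6.0 min | 6.0 min | 6.0 min |

    substrate + reagent → first product + released group (k1 = 1.53 M⁻¹ s⁻¹)
    reagent + first product → bis adduct + released group (k2 = 3.64 M⁻¹ s⁻¹)
    2 reagent → self-condensation product (k3 = 0.0203 M⁻¹ s⁻¹)
    reagent + bis adduct → triple product + released group (k4 = 0.613 M⁻¹ s⁻¹)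

- two of one species on the left: rate k times its square, two consumed each time
- "hardly changes" means that all values lie within two and a half points (for a concentration: within two and a half percent of the largest)
- run time (epsilon): 6.0 min

1. [bis adduct] at the end for epsilon, theta, delta, alpha, gamma, in this order
2. the shape of the row from first to last (falls all the way / hardly changes / rises, then falls / rises all the way / falls, then rises)

She takes the half-life of bis adduct by the step to triple product with reagent as charged, 0.24 min in epsilon, which is short against the run of 6.0 min, and since a larger charge shortens it further, she expects bis adduct to pass on to triple product and the row to fall all the way.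

I answer that her half-life holds reagent at its charge, whereas each addition takes one reagent away, so I reckon with one number, 1.03 for epsilon and 1.92 for delta: the charged reagent as a multiple of the charged substrate, the additions paid for.

A substrate takes one addition to become first product, two to become bis adduct and 3 to become triple product, so with the substrate charge held fixed, my count says that up to two additions paid for, more reagent, here the limiting reagent, buys more bis adduct, and that beyond two it increasingly buys triple product out of bis adduct.

I therefore commit to a row that climbs to delta, which lies just under the crossing, and drops by alpha, where 3.21 additions are paid for; my count places the top but gives no heights, and I grant her the region beyond 3, where reagent can outlast the demand and her clock can run.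

The forecast, on my side of the dispute, reads 0.0254 M, 0.0318 M, 0.0404 M, 0.0033 M and 2.000 × 10⁻⁹ M, a row that rises, then falls, holding that “The three lowest doses exhaust reagent well within 6 min”.

The flask gives 0.0254 M, 0.0318 M, 0.0404 M, 0.00328 M and 2.47 × 10⁻⁹ M, a row that rises, then falls, turning at 0.15 M, close to the 0.156 M that pays two additions per substrate. In delta reagent stands at 0% of its charge by 3.00 min, and of the 1.92 additions paid for, at 6.00 min bis adduct holds 1.04, triple product 0.749, first product 9.38% and self-condensation product the reagent of 0.0441. In alpha, with 3.21 paid for, reagent still stands at 2.06% of its charge at 6.00 min, and bis adduct goes on falling, from 4.21% of the substrate charged at 6.00 min to 0.0841% at 60.0 min.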